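The flask I was asked about was the red run itself, allowed 30 h against the 4.00 h it had been followed.

| flask | D | Q | J | remark | time |
|---|---|---|---|---|---|
| red | 0.051 M | 0.0102 M | 2.6 mM | the very flask that is asked about, followed so far |  |
| flask | 0.051 M | 0.0102 M | 2.6 mM |  | 30 h |

- red (time / h: G / %): 0.333: 6; 0.833: 11; 1.50: 13; 2.50: 24; 4.00: 21

(readings scatter by 1.5 percentage points)



1. the best time, 30 h at the latest, for G
2. the amount of G, in percent of the D charged, at that time

Two numbers in the red run did not go together. Its first two readings gave G a first-order making constant of 0.146 h⁻¹, which with nothing lost meant 44.2 % by 4.00 h, yet its last two readings averaged 22.5 %.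

So I supposed that G was being lost as it was made. If J carries that loss and stays at its charge, then [G] alone sets the order of the loss, which makes it pseudo-first-order. At a stall, making equals loss:

[D] at the stall = 62.3 %

ρ = [G]/[D] = 0.361

loss constant = making constant/ρ = 0.403 h⁻¹

I called ρ the ratio of making to loss. Two rules follow from it:

top of G = ρ raised to the power loss/(loss − making) = 20.3 %

time of top = ln(loss/making)/(loss − making) = 3.95 h

My top lay somewhat under the readings, and in my reckoning G fell after it.

The forecast gave 25 % at 30 h, holding that “All of these give a plateau or a slow creep upward”.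

The flask gave 23.2 % at 5.28 h, and G then fell to 9.53 % by 30.0 h.

    D + Q → X (k = 1.10 M⁻¹ h⁻¹)
    D ⇌ G (K = 0.800, k = 0.140 h⁻¹)
    E + J ⇌ Z + J, rate k3*[J]*[E] forward; the back reaction follows from the equilibrium constant (K = 1.10, k = 9.10 M⁻¹ h⁻¹)
    G + J ⇌ E + J, rate k4*[J]*[G] forward; the back reaction follows from the equilibrium constant (K = 5.80, k = 58.0 M⁻¹ h⁻¹)
    Z ⇌ D (k = 0.00440 h⁻¹)

At the flask's top, ρ stood at 0.450, and the rule on that ratio returns 23.4 %. The neighbour flask was charged with 0.010 M of J. To my read loss constant I added 58 M⁻¹ h⁻¹ times the extra J, which gave 0.833 h⁻¹, so ρ = 0.175 and the rule gives 12.1 %. That neighbour flask reached 13.4 %.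

The data are calculated from invented constants, noise included.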